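**Retrosynthetic overview**
1. Asbestinin 16 ⇐ oxidation of the C6 allylic alcohol ⇐ singlet-oxygen ene reaction on a (6Z)-oxonene ⇐ ring-closing metathesis. The oxonane is the last ring formed.
2. The metathesis diene ⇐ convex-face methallylation at C9 and chelate-controlled allylation at C4 of a tetracyclic lactone–ester.
3. The oxepane ⇐ C3–OH displacing a C16 triflate. C15, C12 and C11 come from hydroboration, then oxidation and reduction at C11.
4. The cyclohexene and the γ-lactone (the future THF ring) ⇐ one ester-tethered intramolecular Diels–Alder reaction of a dienoate/enone. This is the key step.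
5. The Diels–Alder substrate ⇐ L-tartrate acetonide (C1–C4, which supplies C2 and C3), MeI, an acetonyl ylide and 4-methylpentadienoic acid. Ring order: cyclohexene + lactone, then oxepane, then oxonane.

Assumption: names use asbestinin numbering (C1/C10 ring fusion; C2 and C9 on the bridging O; C3(Me)–C8 the rest of the oxonane; C11–C14 the rest of the cyclohexane; C15(Me)–C16 the oxepane arm), and C9 in 17–20 and C6 in 23–24 are epimer mixtures that are erased later, so they carry no stereo label.

**Step 1**
Reactants: 1 dimethyl (4R,5R)-2,2-dimethyl-1,3-dioxolane-4,5-dicarboxylate (L-tartrate acetonide)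
Product: 2 dimethyl (4R,5R)-2,2,4-trimethyl-1,3-dioxolane-4,5-dicarboxylate
Conditions: LDA, THF–DMPU, −78 °C; MeI, −78 °C
Reagents that add atoms: methyl iodide, CI
Why: In this Seebach alkylation of the tartrate acetonide enolate, MeI enters so that the two esters stay trans (net retention), which turns the bought C3 into the C3(Me)(O) quaternary centre and leaves the bought C2 untouched.

**Step 2**
Reactants: 2 dimethyl (4R,5R)-2,2,4-trimethyl-1,3-dioxolane-4,5-dicarboxylate
Product: 4 methyl (4R,5S)-2,2,4-trimethyl-5-[(1E)-3-oxobut-1-enyl]-1,3-dioxolane-4-carboxylate, via methyl (4R,5R)-5-formyl-2,2,4-trimethyl-1,3-dioxolane-4-carboxylate 3 (not isolated)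
Conditions: DIBAL-H (1.05 equiv), CH2Cl2, −78 °C; MeOH; Ph3P=CHC(O)Me, −78 °C → rt
Reagents that add atoms: 1-(triphenylphosphoranylidene)propan-2-one, CC(=O)C=P(c1ccccc1)(c1ccccc1)c1ccccc1
Why: The DIBAL half-reduction takes the ester on the CH carbon rather than the neopentyl-type ester, and the stabilised-ylide Wittig reaction gives the E-enone (C1=C14) without touching C2.

**Step 3**
Reactants: 4 methyl (4R,5S)-2,2,4-trimethyl-5-[(1E)-3-oxobut-1-enyl]-1,3-dioxolane-4-carboxylate
Product: 5 methyl (2R,3S,4E)-2,3-dihydroxy-2-methyl-6-oxohept-4-enoate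
Conditions: TFA–H2O (4:1), 0 °C
Reagents that add atoms: none
Why: Acid-catalysed acetal hydrolysis frees the C2 and C3 hydroxyls and changes no stereocentre.

**Step 4**
Reactants: 6 methacrolein; 7 malonic acid
Product: 8 (2E)-4-methylpenta-2,4-dienoic acid
Conditions: pyridine, piperidine (cat.), 70 °C
Reagents that add atoms: none
Why: The Doebner–Knoevenagel condensation with decarboxylation gives the E-dienoic acid (C9–C13 plus the C12 methyl).

**Step 5**
Reactants: 5 methyl (2R,3S,4E)-2,3-dihydroxy-2-methyl-6-oxohept-4-enoate; 8 (2E)-4-methylpenta-2,4-dienoic acid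
Product: 9 C2-O-[(2E)-4-methylpenta-2,4-dienoyl] ester of 5 (tertiary C3–OH free)
Conditions: DCC, DMAP (cat.), CH2Cl2, 0 °C
Reagents that add atoms: none
Why: The Steglich esterification acylates only the secondary allylic OH, because the tertiary α-hydroxy-ester OH is too hindered.

**Step 6**
Reactants: 9 C2-O-dienoate ester
Product: 11 cis-fused bicyclic γ-lactone (C9 lactone C=O, C11=C12(Me) cyclohexene, C14 acetyl, C2 carrying C3(Me)(OH)CO2Me; C1, C2, C3, C10, C14 as in 25), via trans-fused lactone (C10 epimer of 11) 10 (not isolated)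
Conditions: PhMe (5 mM), BHT, 160 °C (sealed); then DBU (0.3 equiv), rt
Reagents that add atoms: none
Why: In this intramolecular Diels–Alder reaction the three-atom ester tether fixes the regiochemistry and brings the diene to the C1 face syn to the C2–O bond through the rotamer with C2–H inside and the quaternary C3 anti (sets C1), the E-alkene carries the C2/C15 trans relation into C14, and DBU epimerises C10 of the trans-lactone to the more stable cis-lactone.

**Step 7**
Reactants: 11 cis-fused bicyclic γ-lactone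
Product: 12 C14-isopropenyl lactone
Conditions: Ph3PCH3Br, KOt-Bu, THF, 0 °C
Reagents that add atoms: methyltriphenylphosphonium bromide, C[P+](c1ccccc1)(c1ccccc1)c1ccccc1.[Br-]
Why: The Wittig methylenation is selective for the ketone over the lactone and ester, and C14 already has its thermodynamically preferred (equatorial) configuration, so it cannot be lost.

**Step 8**
Reactants: 12 C14-isopropenyl lactone
Product: 13 triol (C16–OH, 11-epi C11–OH, C3–OH; C12 and C15 as in 25)
Conditions: 9-BBN (3.5 equiv), THF, rt then 65 °C; NaBO3·4H2O, H2O, rt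
Reagents that add atoms: sodium perborate, [Na+].[O-]OB=O
Why: In this hydroboration–oxidation the isopropenyl group reacts in its C14–H-eclipsed rotamer from the side away from C1 (isopulegol-type 1,2-induction, sets C15), and the ring alkene takes H and B syn from the convex face of H1/H10, which sets C12 and gives a C11 alcohol that is corrected in steps 10 and 11.

**Step 9**
Reactants: 13 triol
Product: 15 oxepane lactone alcohol (C3–O–C16 ring closed, 11-epi C11–OH), via C16 primary triflate 14 (not isolated)
Conditions: Tf2O (1.05 equiv), 2,6-lutidine, CH2Cl2, −78 → 0 °C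
Reagents that add atoms: none
Why: Only the primary OH is triflated, and the neighbouring tertiary C3–OH displaces it in an intramolecular SN2 (Williamson-type) etherification that touches no stereocentre.

**Step 10**
Reactants: 15 oxepane lactone alcohol
Product: 16 C11 ketone
Conditions: DMP (1.3 equiv), CH2Cl2, 0 °C → rt
Reagents that add atoms: none
Why: The Dess–Martin oxidation is non-basic, so the axial, epimerisable C12 methyl next to the new ketone is kept.

**Step 11**
Reactants: 16 C11 ketone
Product: 17 C9 lactol / C4 aldehyde / C11 alcohol (C11 as in 25)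
Conditions: DIBAL-H (3.3 equiv), CH2Cl2, −78 °C; Rochelle salt
Reagents that add atoms: none
Why: In this DIBAL reduction hydride reaches the C11 ketone axially from the convex face because the axial C12–Me and C10–C9 bonds block the other face (sets C11, equatorial OH), while at −78 °C the lactone stops at the lactol and the chelated α-alkoxy ester stops at the aldehyde.

**Step 12**
Reactants: 17 lactol–aldehyde–alcohol
Product: 18 C9,C11-diacetate aldehyde
Conditions: Ac2O, pyridine, DMAP (cat.), 0 °C → rt
Reagents that add atoms: acetic anhydride, CC(=O)OC(C)=O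
Why: One acetylation installs the permanent C11 acetate and the anomeric C9 acetate leaving group, and the non-enolisable C4 aldehyde is untouched.

**Step 13**
Reactants: 18 C9,C11-diacetate aldehyde
Product: 19 C4 homoallylic alcohol (C4 as in 25)
Conditions: allylSnBu3, MgBr2·OEt2, CH2Cl2, −78 → −40 °C
Reagents that add atoms: allyltributylstannane, C=CC[Sn](CCCC)(CCCC)CCCC
Why: In this Keck chelation-controlled allylation Mg bridges the aldehyde O and the oxepane O on C3, and the allyl group attacks the Cram chelate from the C3–CH3 side, opposite C2, which sets C4.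

**Step 14**
Reactants: 19 C4 homoallylic alcohol
Product: 20 C4 octanoate
Conditions: n-C7H15COCl, pyridine, DMAP (cat.), CH2Cl2, 0 °C → rt
Reagents that add atoms: octanoyl chloride, CCCCCCCC(=O)Cl
Why: DMAP-catalysed acylation of the only free hydroxyl proceeds with retention at C4.

**Step 15**
Reactants: 20 C4 octanoate
Product: 21 C9-methallyl, C4-allyl metathesis precursor (C9 as in 25)
Conditions: methallylSiMe3, TMSOTf (0.2 equiv), CH2Cl2, −78 °C
Reagents that add atoms: methallyltrimethylsilane, C=C(C)C[Si](C)(C)C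
Why: In this Hosomi–Sakurai C-glycosidation the C9 oxocarbenium ion of the cis-fused bicycle is attacked on its convex face, anti to the C10–C11 bond, which sets C9 cis to C3 across the ring oxygen.

**Step 16**
Reactants: 21 metathesis precursor
Product: 22 (6Z)-oxonene tetracycle (C6=C7(Me))
Conditions: Grubbs II (10 mol %), PhMe (1 mM), 80 °C
Reagents that add atoms: none
Why: Ring-closing metathesis of the terminal alkene and the 1,1-disubstituted alkene, both held on the same face of the THF ring, closes the nine-membered ring, which can hold only the Z-alkene.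

**Step 17**
Reactants: 22 (6Z)-oxonene tetracycle
Product: 24 C6 allylic alcohol with C7 exocyclic methylene, via C6 allylic hydroperoxide 23 (not isolated)
Conditions: O2, TPP, hν, CH2Cl2, 0 °C; then PPh3
Reagents that add atoms: dioxygen, O=O
Why: In the Schenck ene reaction singlet oxygen attacks the outer alkene face and takes H from the freely rotating C19 methyl, because the ring C5–H and C8–H bonds lie near the alkene plane, and the C6 configuration is erased in step 18.

**Step 18**
Reactants: 24 C6 allylic alcohol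
Product: 25 asbestinin 16
Conditions: DMP (1.5 equiv), CH2Cl2, 0 °C → rt
Reagents that add atoms: none
Why: The neutral Dess–Martin oxidation gives the enone without E1cB loss of the β-octanoate and touches no stereocentre.

**Compound list**
1 | dimethyl (4R,5R)-2,2-dimethyl-1,3-dioxolane-4,5-dicarboxylate | COC(=O)[C@@H]1OC(C)(C)O[C@H]1C(=O)OC | starting material
2 | dimethyl (4R,5R)-2,2,4-trimethyl-1,3-dioxolane-4,5-dicarboxylate | COC(=O)[C@@H]1OC(C)(C)O[C@@]1(C)C(=O)OC | intermediate
3 | methyl (4R,5R)-5-formyl-2,2,4-trimethyl-1,3-dioxolane-4-carboxylate | O=C[C@@H]1OC(C)(C)O[C@@]1(C)C(=O)OC | intermediate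
4 | methyl (4R,5S)-2,2,4-trimethyl-5-[(1E)-3-oxobut-1-enyl]-1,3-dioxolane-4-carboxylate | CC(=O)/C=C/[C@@H]1OC(C)(C)O[C@@]1(C)C(=O)OC | intermediate
5 | methyl (2R,3S,4E)-2,3-dihydroxy-2-methyl-6-oxohept-4-enoate | CC(=O)/C=C/[C@H](O)[C@@](C)(O)C(=O)OC | intermediate
6 | methacrolein | C=C(C)C=O | starting material
7 | malonic acid | OC(=O)CC(=O)O | starting material
8 | (2E)-4-methylpenta-2,4-dienoic acid | C=C(C)/C=C/C(=O)O | intermediate
9 | C2-O-[(2E)-4-methylpenta-2,4-dienoyl] ester of 5 | C=C(C)/C=C/C(=O)O[C@@H](/C=C/C(C)=O)[C@@](C)(O)C(=O)OC | intermediate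
10 | trans-fused Diels–Alder lactone (C10 epimer of 11) | O=C1O[C@H]([C@@](C)(O)C(=O)OC)[C@H]2[C@H](C(C)=O)CC(C)=C[C@H]12 | intermediate
11 | cis-fused Diels–Alder lactone, C14 acetyl | O=C1O[C@H]([C@@](C)(O)C(=O)OC)[C@H]2[C@H](C(C)=O)CC(C)=C[C@@H]12 | intermediate
12 | C14-isopropenyl lactone | O=C1O[C@H]([C@@](C)(O)C(=O)OC)[C@H]2[C@H](C(C)=C)CC(C)=C[C@@H]12 | intermediate
13 | triol (C16–OH, 11-epi C11–OH, C3–OH) | O=C1O[C@H]([C@@](C)(O)C(=O)OC)[C@H]2[C@H]([C@@H](C)CO)C[C@@H](C)[C@H](O)[C@@H]12 | intermediate
14 | C16 primary triflate of 13 | O=C1O[C@H]([C@@](C)(O)C(=O)OC)[C@H]2[C@H]([C@@H](C)COS(=O)(=O)C(F)(F)F)C[C@@H](C)[C@H](O)[C@@H]12 | intermediate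
15 | oxepane lactone alcohol (11-epi) | O=C1O[C@H]2[C@H]3[C@@H](C[C@@H](C)[C@H](O)[C@@H]13)[C@@H](C)CO[C@@]2(C)C(=O)OC | intermediate
16 | oxepane lactone C11 ketone | O=C1O[C@H]2[C@H]3[C@@H](C[C@@H](C)C(=O)[C@@H]13)[C@@H](C)CO[C@@]2(C)C(=O)OC | intermediate
17 | C9 lactol, C4 aldehyde, C11 alcohol | OC1O[C@H]2[C@H]3[C@@H](C[C@@H](C)[C@@H](O)[C@@H]13)[C@@H](C)CO[C@@]2(C)C=O | intermediate
18 | C9,C11-diacetate C4 aldehyde | CC(=O)OC1O[C@H]2[C@H]3[C@@H](C[C@@H](C)[C@@H](OC(C)=O)[C@@H]13)[C@@H](C)CO[C@@]2(C)C=O | intermediate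
19 | C4 homoallylic alcohol | CC(=O)OC1O[C@H]2[C@H]3[C@@H](C[C@@H](C)[C@@H](OC(C)=O)[C@@H]13)[C@@H](C)CO[C@@]2(C)[C@H](O)CC=C | intermediate
20 | C4 octanoate | CC(=O)OC1O[C@H]2[C@H]3[C@@H](C[C@@H](C)[C@@H](OC(C)=O)[C@@H]13)[C@@H](C)CO[C@@]2(C)[C@H](OC(=O)CCCCCCC)CC=C | intermediate
21 | C9-methallyl, C4-allyl metathesis precursor | C=C(C)C[C@@H]1O[C@H]2[C@H]3[C@@H](C[C@@H](C)[C@@H](OC(C)=O)[C@H]31)[C@@H](C)CO[C@@]2(C)[C@H](OC(=O)CCCCCCC)CC=C | intermediate
22 | (6Z)-oxonene tetracycle | C1[C@@H]2O[C@H]3[C@H]4[C@@H](C[C@@H](C)[C@@H](OC(C)=O)[C@H]42)[C@@H](C)CO[C@@]3(C)[C@H](OC(=O)CCCCCCC)C/C=C1/C | intermediate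
23 | C6 allylic hydroperoxide, C7 exocyclic methylene | C=C1C[C@@H]2O[C@H]3[C@H]4[C@@H](C[C@@H](C)[C@@H](OC(C)=O)[C@H]42)[C@@H](C)CO[C@@]3(C)[C@H](OC(=O)CCCCCCC)CC1OO | intermediate
24 | C6 allylic alcohol, C7 exocyclic methylene | C=C1C[C@@H]2O[C@H]3[C@H]4[C@@H](C[C@@H](C)[C@@H](OC(C)=O)[C@H]42)[C@@H](C)CO[C@@]3(C)[C@H](OC(=O)CCCCCCC)CC1O | intermediate
25 | asbestinin 16 | C=C1C[C@@H]2O[C@H]3[C@H]4[C@@H](C[C@@H](C)[C@@H](OC(C)=O)[C@H]42)[C@@H](C)CO[C@@]3(C)[C@H](OC(=O)CCCCCCC)CC1=O | target

**Step count:** 18 steps in total. The longest linear sequence is 17 steps (1 → 25 through steps 1–3 and 5–18).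

**The three steps most likely to fail**

Step 6 (Diels–Alder). Diene and dienophile are both electron-poor and the dienophile is hindered, so the triene may decompose before it cyclises. The fallback sets out from 9. The enone carbonyl is methylenated first (Ph3P=CH2) to give the tetraene ester F1. Its C1=C14 bond now belongs to an electron-richer 1,3-diene, which matches the electron-poor dienoate. Heating at lower temperature followed by DBU gives the isopropenyl lactone directly, so the fallback comes back at 12. The E-alkene still fixes C14, and the same C2 rotamer fixes C1.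

Step 13 (allylation). MgBr2 may ionise the anomeric acetate, or the new C4–OH may attack C9. The fallback sets out from 17, before acetylation. The free lactol–aldehyde is allylated under the same chelating conditions and then treated with CSA. The new C4–OH closes onto C9 and gives the bridged C4–O–C9 bicyclic acetal F2, which masks both positions. Acetylation of the only free hydroxyl (C11) gives the acetal acetate F3. Methallyltrimethylsilane/TiCl4 opens the acetal at C9 from the convex face to give the C9-methallyl C4-alcohol F4. Octanoylation then brings the route back at 21.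

Step 17 (ene reaction). Hydrogen may be taken from C5 or C8 instead of the C19 methyl. The fallback sets out from 22. m-CPBA gives the C6,C7-epoxide F5. TMSOTf/2,6-lutidine and then DBU open it at the tertiary C7 with loss of a C19 hydrogen, giving the C6 allylic trimethylsilyl ether F6. Dilute aqueous acid removes the silyl group, and the fallback comes back at 24.

**Further compounds**
F1 | step 6 | tetraene ester (C15 methylenated 9) | C=C(C)/C=C/C(=O)O[C@@H](/C=C/C(C)=C)[C@@](C)(O)C(=O)OC
F2 | step 13 | bridged C4–O–C9 bicyclic acetal, C4 allyl, C11–OH free | [C@@H]15O[C@H]2[C@H]3[C@@H](C[C@@H](C)[C@@H](O)[C@@H]13)[C@@H](C)CO[C@@]2(C)[C@@H](CC=C)O5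
F3 | step 13 | bridged bicyclic acetal C11 acetate | [C@@H]15O[C@H]2[C@H]3[C@@H](C[C@@H](C)[C@@H](OC(C)=O)[C@@H]13)[C@@H](C)CO[C@@]2(C)[C@@H](CC=C)O5
F4 | step 13 | C9-methallyl C4-alcohol C11 acetate | C=C(C)C[C@@H]1O[C@H]2[C@H]3[C@@H](C[C@@H](C)[C@@H](OC(C)=O)[C@H]31)[C@@H](C)CO[C@@]2(C)[C@H](O)CC=C
F5 | step 17 | C6,C7-epoxide of 22 | C1[C@@H]2O[C@H]3[C@H]4[C@@H](C[C@@H](C)[C@@H](OC(C)=O)[C@H]42)[C@@H](C)CO[C@@]3(C)[C@H](OC(=O)CCCCCCC)CC5OC15C
F6 | step 17 | C6 allylic trimethylsilyl ether, C7 exocyclic methylene | C=C1C[C@@H]2O[C@H]3[C@H]4[C@@H](C[C@@H](C)[C@@H](OC(C)=O)[C@H]42)[C@@H](C)CO[C@@]3(C)[C@H](OC(=O)CCCCCCC)CC1O[Si](C)(C)C
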